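**Retrosynthetic overview**

1. The target is the closed hemiketal form of a (2R)-2',6'-dihydroxyflavanone. The last cut is C4–O2' (ring–chain tautomerism once ring B is unmasked). Before it come O1–C8a of ring C (SNAr of the C2 alkoxide at C8a–F, ortho to the C4 ketone) and C4–C4a (aryllithium plus an (R)-β-silyloxy aldehyde made by Brown allylboration).
2. Key disconnection: pyran ring D is cut at C3''–C2'' and at O–C7 at the chromanone oxidation level. This is a domino aldol/SNAr between the C6 acetyl group and acetone; the C4'' carbonyl is then removed by reduction and dehydration.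
3. Enabling feature: on ring A each ring-closing oxygen (the ring D oxygen on C7, O1 on C8a) is ortho to a carbon carrying a carbonyl-level carbon (C6–C4'', C4a–C4). An ortho acyl group is both the enolate precursor and the activator of the ortho C–F bond, so ring A can be bought as 3,5-difluoroanisole and the O–C(CH3)2 unit of acetone enters intact.
4. All ring A substituents enter by F/OMe-directed lithiation (C8 prenyl between the two F, then C6 acetyl, then the C4a acyl chain). This fixes the linear pyran fusion and the 8-prenyl position without the regiochemical ambiguity of phloroglucinol chemistry.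
5. Order of ring formation: ring A (bought) → ring D (step 3, alkene in step 5) → ring C (step 12) → hemiketal ring (step 13); ring B is bought.

Key step: step 3

Assumption: the target is taken to be the thermodynamically preferred closed tautomer of flavanone 27, so the C4–O2' bond forms spontaneously, and the bicyclo[3.3.1] geometry allows only (4R) from (2R).
Locants: flavanone numbering (O1, C2–C4, C4a, C5–C8, C8a; ring B primed); ring D double-primed (C2'' carries the two methyl groups, C3''=C4'').

**Route**

Step 1
Reactants: 1 3,5-difluoroanisole; 2 prenyl bromide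
Product: 4 1,3-difluoro-5-methoxy-2-(3-methylbut-2-en-1-yl)benzene, via aryllithium 3 (not isolated)
Conditions: n-BuLi, THF, −78 °C; CuBr·SMe2 (1 equiv), then 2, −78 → 0 °C
Reagents that add atoms: none
Why: Fluorine-directed ortho-lithiation takes the most acidic C–H, the one between the two fluorine atoms, and copper-mediated allylic substitution with 2 at its primary carbon (SN2) puts the linear prenyl group on the future C8; no stereocentre is formed.

Step 2
Reactants: 4 1,3-difluoro-5-methoxy-2-(3-methylbut-2-en-1-yl)benzene; 5 N-methoxy-N-methylacetamide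
Product: 7 1-[2,4-difluoro-6-methoxy-3-(3-methylbut-2-en-1-yl)phenyl]ethan-1-one, via aryllithium 6 (not isolated)
Conditions: n-BuLi, THF, −78 °C; then 5, −78 → 0 °C; H2O
Reagents that add atoms: none
Why: Directed ortho-metalation between OMe and F (the two remaining ring C–H are equivalent by symmetry) followed by Weinreb ketone synthesis should give the methyl ketone on the future C6 without over-addition; no stereocentre is formed.

Step 3
Reactants: 7 1-[2,4-difluoro-6-methoxy-3-(3-methylbut-2-en-1-yl)phenyl]ethan-1-one; 8 acetone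
Product: 11 7-fluoro-5-methoxy-2,2-dimethyl-8-(3-methylbut-2-en-1-yl)chroman-4-one, via lithium enolate 9 (not isolated), via lithium aldolate 10 (not isolated)
Conditions: LiN(SiMe3)2 (1.05 equiv), THF, −78 °C; 8 (5 equiv), −78 °C; then DMPU, −78 → 25 °C
Reagents that add atoms: none
Why: Proposed new method: the kinetic lithium enolate 9 adds to acetone to give the tertiary aldolate 10 (new CH2–C(CH3)2 bond, the later C3''–C2'' bond), and on warming with DMPU the alkoxide displaces the fluoride on C7, which is ortho to the acyl group, by addition–elimination through a Meisenheimer intermediate whose charge rests on the carbonyl (new O–C7 bond). The closest known reactions are the Kabbe chromanone synthesis (same ring from an ortho-hydroxyacetophenone and a ketone, with opposite polarity at oxygen) and the stepwise sequence of aldol addition and base-mediated intramolecular SNAr of 1-(2-fluoroaryl)-3-hydroxyalkan-1-ones. Ring D closes by a six-membered attack of oxygen on the aromatic sp2 carbon C7 (6-exo-trig type, the charge-accepting C7=C8 bond lying outside the new ring). No stereocentre is formed. The step needs ortho displacement to win over intermolecular attack at the para fluorine (C8a–F) and needs the reversible ketone–ketone aldol to be drained forward. The six-membered ring size, the excess of acetone and the irreversible loss of LiF should secure this, because retro-aldol only returns 9 and acetone, which add again.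

Step 4
Reactants: 11 7-fluoro-5-methoxy-2,2-dimethyl-8-(3-methylbut-2-en-1-yl)chroman-4-one
Product: 12 7-fluoro-5-methoxy-2,2-dimethyl-8-(3-methylbut-2-en-1-yl)chroman-4-ol (racemic)
Conditions: NaBH4, MeOH/THF, 0 → 25 °C
Reagents that add atoms: none
Why: Hydride reduction of the aryl ketone with NaBH4 leaves the alkene and the now weakly activated C–F bond alone; the new carbinol centre is formed as a racemate and is destroyed in step 5.

Step 5
Reactants: 12 7-fluoro-5-methoxy-2,2-dimethyl-8-(3-methylbut-2-en-1-yl)chroman-4-ol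
Product: 14 7-fluoro-5-methoxy-2,2-dimethyl-8-(3-methylbut-2-en-1-yl)-2H-chromene, via mesylate 13 (not isolated)
Conditions: MsCl, Et3N (excess), CH2Cl2, 0 → 25 °C
Reagents that add atoms: none
Why: Mesylation of the electron-rich benzylic alcohol and elimination (E1/E2) under the amine base should give the 2H-chromene without exposing it to acid; the quaternary C2'' allows only the C3''=C4'' alkene.

Step 6
Reactants: 15 2,6-dihydroxybenzaldehyde
Product: 16 2,6-bis(methoxymethoxy)benzaldehyde
Conditions: NaH, MOMCl, DMF, 0 → 25 °C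
Reagents that add atoms: chloromethyl methyl ether (MOMCl) COCCl
Why: Williamson-type O-alkylation of both phenoxides gives the bis-acetal, which is stable to all basic and organometallic steps that follow.

Step 7
Reactants: 16 2,6-bis(methoxymethoxy)benzaldehyde; 17 B-allyldiisopinocampheylborane from (−)-α-pinene
Product: 18 (1R)-1-[2,6-bis(methoxymethoxy)phenyl]but-3-en-1-ol
Conditions: 17 (1 M in pentane), Et2O, −78 °C; then NaOH, H2O2, 0 → 25 °C
Reagents that add atoms: none
Why: Brown asymmetric allylboration through a closed chair transition state with the aryl group equatorial, in which the isopinocampheyl groups derived from (−)-α-pinene direct allyl transfer to the Re face of the aldehyde and so set the (R)-carbinol (reagent control).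

Step 8
Reactants: 18 (1R)-1-[2,6-bis(methoxymethoxy)phenyl]but-3-en-1-ol
Product: 19 (1R)-1-[2,6-bis(methoxymethoxy)phenyl]but-3-en-1-yl tert-butyldimethylsilyl ether
Conditions: TBSCl, imidazole, DMF, 25 → 40 °C
Reagents that add atoms: tert-butyldimethylsilyl chloride (TBSCl) CC(C)(C)[Si](C)(C)Cl
Why: Silyl ether formation at oxygen under conditions that leave the aryl MOM acetals intact; the C–O bond of the stereocentre is not touched.

Step 9
Reactants: 19 (1R)-1-[2,6-bis(methoxymethoxy)phenyl]but-3-en-1-yl tert-butyldimethylsilyl ether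
Product: 21 (3R)-3-[2,6-bis(methoxymethoxy)phenyl]-3-[(tert-butyldimethylsilyl)oxy]propanal, via ozonide 20 (not isolated)
Conditions: O3 (stopped at the end point), CH2Cl2, −78 °C; then PPh3, −78 → 25 °C
Reagents that add atoms: ozone [O-][O+]=O
Why: Ozonolysis of the terminal alkene with reductive work-up gives the β-silyloxy aldehyde; the alkene reacts much faster than the arene at −78 °C and the β-stereocentre is not involved.

Step 10
Reactants: 14 7-fluoro-5-methoxy-2,2-dimethyl-8-(3-methylbut-2-en-1-yl)-2H-chromene; 21 (3R)-3-[2,6-bis(methoxymethoxy)phenyl]-3-[(tert-butyldimethylsilyl)oxy]propanal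
Product: 23 (3R)-3-[2,6-bis(methoxymethoxy)phenyl]-3-[(tert-butyldimethylsilyl)oxy]-1-[7-fluoro-5-methoxy-2,2-dimethyl-8-(3-methylbut-2-en-1-yl)-2H-chromen-6-yl]propan-1-ol (both C1 epimers), via aryllithium 22 (not isolated)
Conditions: n-BuLi, THF, −78 °C; then 21, −78 °C; H2O
Reagents that add atoms: none
Why: Directed ortho-lithiation at the only ring C–H, between OMe (C5) and F (C8a), and 1,2-addition of the aryllithium to the aldehyde form the C4–C4a bond; the new carbinol centre is formed without control and is oxidised in step 11.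

Step 11
Reactants: 23 (3R)-3-[2,6-bis(methoxymethoxy)phenyl]-3-[(tert-butyldimethylsilyl)oxy]-1-[7-fluoro-5-methoxy-2,2-dimethyl-8-(3-methylbut-2-en-1-yl)-2H-chromen-6-yl]propan-1-ol
Product: 24 (3R)-3-[2,6-bis(methoxymethoxy)phenyl]-3-[(tert-butyldimethylsilyl)oxy]-1-[7-fluoro-5-methoxy-2,2-dimethyl-8-(3-methylbut-2-en-1-yl)-2H-chromen-6-yl]propan-1-one
Conditions: Dess–Martin periodinane, CH2Cl2, 0 → 25 °C
Reagents that add atoms: none
Why: Dess–Martin oxidation of the benzylic alcohol gives the aryl ketone that will be C4 without touching the alkenes or the silyloxy-bearing C2 centre.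

Step 12
Reactants: 24 (3R)-3-[2,6-bis(methoxymethoxy)phenyl]-3-[(tert-butyldimethylsilyl)oxy]-1-[7-fluoro-5-methoxy-2,2-dimethyl-8-(3-methylbut-2-en-1-yl)-2H-chromen-6-yl]propan-1-one
Product: 26 (2R)-2-[2,6-bis(methoxymethoxy)phenyl]-5-methoxy-8,8-dimethyl-10-(3-methylbut-2-en-1-yl)-2,3-dihydro-4H,8H-pyrano[3,2-g]chromen-4-one, via ammonium alkoxide 25 (not isolated)
Conditions: TBAF (dried over 4 Å sieves), THF, 0 °C
Reagents that add atoms: none
Why: Fluoride desilylation releases the C2 alkoxide, which closes ring C by intramolecular SNAr (addition–elimination, six-membered) at C8a–F ortho to the C4 ketone; the C2–O bond is never broken, so the (R) configuration is retained.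

Step 13
Reactants: 26 (2R)-2-[2,6-bis(methoxymethoxy)phenyl]-5-methoxy-8,8-dimethyl-10-(3-methylbut-2-en-1-yl)-2,3-dihydro-4H,8H-pyrano[3,2-g]chromen-4-one
Product: 28 CNP0170313.2 (the (2R,4R) C4–O2' bridged hemiketal of 27), via open flavanone 27 (not isolated)
Conditions: NaHSO4·SiO2, CH2Cl2 (wet), 25 °C
Reagents that add atoms: none
Why: Mild heterogeneous acid hydrolysis of the two phenolic MOM acetals frees the 2'-OH, which adds to the C4 ketone (ring–chain tautomerism); the C4 centre is set by substrate control, since the bicyclo[3.3.1] geometry allows only (4R) from (2R).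

**Compound list**

1 | 3,5-difluoroanisole (1,3-difluoro-5-methoxybenzene) | COc1cc(F)cc(F)c1 | starting material
2 | prenyl bromide (1-bromo-3-methylbut-2-ene) | CC(C)=CCBr | starting material
3 | (2,6-difluoro-4-methoxyphenyl)lithium | [Li]c1c(F)cc(OC)cc1F | intermediate
4 | 1,3-difluoro-5-methoxy-2-(3-methylbut-2-en-1-yl)benzene | COc1cc(F)c(CC=C(C)C)c(F)c1 | intermediate
5 | N-methoxy-N-methylacetamide | CC(=O)N(C)OC | starting material
6 | [2,4-difluoro-6-methoxy-3-(3-methylbut-2-en-1-yl)phenyl]lithium | [Li]c1c(OC)cc(F)c(CC=C(C)C)c1F | intermediate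
7 | 1-[2,4-difluoro-6-methoxy-3-(3-methylbut-2-en-1-yl)phenyl]ethan-1-one | CC(=O)c1c(OC)cc(F)c(CC=C(C)C)c1F | intermediate
8 | acetone | CC(C)=O | starting material
9 | lithium enolate of 7 | [Li]OC(=C)c1c(OC)cc(F)c(CC=C(C)C)c1F | intermediate
10 | lithium aldolate (lithium salt of the 3-hydroxy-3-methylbutan-1-one of 7) | [Li]OC(C)(C)CC(=O)c1c(OC)cc(F)c(CC=C(C)C)c1F | intermediate
11 | 7-fluoro-5-methoxy-2,2-dimethyl-8-(3-methylbut-2-en-1-yl)chroman-4-one | COc1cc(F)c(CC=C(C)C)c2OC(C)(C)CC(=O)c12 | intermediate
12 | 7-fluoro-5-methoxy-2,2-dimethyl-8-(3-methylbut-2-en-1-yl)chroman-4-ol, racemic | COc1cc(F)c(CC=C(C)C)c2OC(C)(C)CC(O)c12 | intermediate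
13 | methanesulfonate of 12 | COc1cc(F)c(CC=C(C)C)c2OC(C)(C)CC(OS(C)(=O)=O)c12 | intermediate
14 | 7-fluoro-5-methoxy-2,2-dimethyl-8-(3-methylbut-2-en-1-yl)-2H-chromene | COc1cc(F)c(CC=C(C)C)c2OC(C)(C)C=Cc12 | intermediate
15 | 2,6-dihydroxybenzaldehyde | O=Cc1c(O)cccc1O | starting material
16 | 2,6-bis(methoxymethoxy)benzaldehyde | O=Cc1c(OCOC)cccc1OCOC | intermediate
17 | B-allyldiisopinocampheylborane with both isopinocampheyl groups from (−)-α-pinene (l-Ipc2B-allyl, sold as the (+)-reagent) | C=CCB([C@H]1C[C@H]2C[C@@H]([C@@H]1C)C2(C)C)[C@H]1C[C@H]2C[C@@H]([C@@H]1C)C2(C)C | starting material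
18 | (1R)-1-[2,6-bis(methoxymethoxy)phenyl]but-3-en-1-ol | C=CC[C@@H](O)c1c(OCOC)cccc1OCOC | intermediate
19 | tert-butyldimethylsilyl ether of 18, (R) | C=CC[C@@H](O[Si](C)(C)C(C)(C)C)c1c(OCOC)cccc1OCOC | intermediate
20 | secondary ozonide (3-substituted 1,2,4-trioxolane) of 19 | C1OC(C[C@@H](O[Si](C)(C)C(C)(C)C)c2c(OCOC)cccc2OCOC)OO1 | intermediate
21 | (3R)-3-[2,6-bis(methoxymethoxy)phenyl]-3-[(tert-butyldimethylsilyl)oxy]propanal | O=CC[C@@H](O[Si](C)(C)C(C)(C)C)c1c(OCOC)cccc1OCOC | intermediate
22 | [7-fluoro-5-methoxy-2,2-dimethyl-8-(3-methylbut-2-en-1-yl)-2H-chromen-6-yl]lithium | [Li]c1c(OC)c2C=CC(C)(C)Oc2c(CC=C(C)C)c1F | intermediate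
23 | (3R)-3-[2,6-bis(methoxymethoxy)phenyl]-3-[(tert-butyldimethylsilyl)oxy]-1-[7-fluoro-5-methoxy-2,2-dimethyl-8-(3-methylbut-2-en-1-yl)-2H-chromen-6-yl]propan-1-ol, C1 epimers | COc1c(C(O)C[C@@H](O[Si](C)(C)C(C)(C)C)c2c(OCOC)cccc2OCOC)c(F)c(CC=C(C)C)c2OC(C)(C)C=Cc12 | intermediate
24 | the corresponding propan-1-one (aryl ketone), (3R) | COc1c(C(=O)C[C@@H](O[Si](C)(C)C(C)(C)C)c2c(OCOC)cccc2OCOC)c(F)c(CC=C(C)C)c2OC(C)(C)C=Cc12 | intermediate
25 | tetrabutylammonium (1R)-alkoxide formed from 24 by loss of the silyl group | CCCC[N+](CCCC)(CCCC)CCCC.COc1c(C(=O)C[C@@H]([O-])c2c(OCOC)cccc2OCOC)c(F)c(CC=C(C)C)c2OC(C)(C)C=Cc12 | intermediate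
26 | (2R)-2-[2,6-bis(methoxymethoxy)phenyl]-5-methoxy-8,8-dimethyl-10-(3-methylbut-2-en-1-yl)-2,3-dihydro-4H,8H-pyrano[3,2-g]chromen-4-one | COc1c2c(c(CC=C(C)C)c3c1C(=O)C[C@@H](O3)c1c(OCOC)cccc1OCOC)OC(C)(C)C=C2 | intermediate
27 | (2R)-2-(2,6-dihydroxyphenyl)-5-methoxy-8,8-dimethyl-10-(3-methylbut-2-en-1-yl)-2,3-dihydro-4H,8H-pyrano[3,2-g]chromen-4-one (open flavanone) | COc1c2c(c(CC=C(C)C)c3c1C(=O)C[C@@H](O3)c1c(O)cccc1O)OC(C)(C)C=C2 | intermediate
28 | CNP0170313.2, the (2R,4R) hemiketal of 27 with a C4–O2' bridge (2,6-dioxabicyclo[3.3.1]nonane core) | COc1c2c(c(CC=C(C)C)c3c1[C@@]1(O)C[C@@H](O3)c3c(O)cccc3O1)OC(C)(C)C=C2 | target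

**Step count and risks**

Total step count: 13. Longest linear sequence: 9 steps (steps 1–5 and 10–13); the ring B fragment takes steps 6–9.

Steps most likely to fail:

1. Step 3 (Proposed new method). The reversible ketone–ketone aldol may not be drained by ring closure fast enough. Proton transfer to acetone, dehydration of the aldolate or intermolecular displacement of the para fluorine could then take over. Fallback (stepwise, known chemistry): it sets out from 7, which is converted with TMSOTf and Et3N into the trimethylsilyl enol ether F1. A Mukaiyama aldol addition of F1 to acetone 8 (TiCl4, CH2Cl2, −78 °C) gives the isolated β-hydroxy ketone F2. F2 is closed separately by intramolecular SNAr (NaH, THF, 0 → 25 °C), and the route is rejoined at 11.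

2. Step 12. The free β-alkoxy ketone may undergo retro-aldol cleavage or E1cB dehydration before the ring closes, or the product may open at C2–O1 under the basic fluoride; either would cost material or enantiopurity. Fallback (ring C closed one oxidation level lower): it sets out from 23, which TBAF converts into the diol F3. With KOC(CH3)3 in DMSO at 60 °C the C2 alkoxide displaces C8a–F to give the flavan-4-ol F4. No carbonyl is present at this stage, so neither retro-aldol nor elimination can occur, and alkoxide SNAr on non-activated aryl fluorides is known for chromans. Dess–Martin oxidation of F4 rejoins the route at 26.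

3. Step 13. During acetal hydrolysis the electron-rich chromene or the prenyl alkene may be protonated (hydration, dimerisation). Acid may also ionise the C2–O1 bond of the open flavanone, with loss of configuration. Fallback (aprotic silyl-transfer deprotection instead of Brønsted acid hydrolysis): it sets out from 26. TMSOTf and 2,2'-bipyridyl in CH2Cl2 at 0 °C convert both aryl MOM ethers into the bis(trimethylsilyl) ether F5. F5 is hydrolysed by water at neutral pH on work-up and closes to the hemiketal, rejoining the route at 28.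

**Further compounds**

F1 | step 3 | trimethylsilyl enol ether of 7 | C=C(O[Si](C)(C)C)c1c(OC)cc(F)c(CC=C(C)C)c1F
F2 | step 3 | 1-[2,4-difluoro-6-methoxy-3-(3-methylbut-2-en-1-yl)phenyl]-3-hydroxy-3-methylbutan-1-one | CC(C)(O)CC(=O)c1c(OC)cc(F)c(CC=C(C)C)c1F
F3 | step 12 | (3R)-3-[2,6-bis(methoxymethoxy)phenyl]-1-[7-fluoro-5-methoxy-2,2-dimethyl-8-(3-methylbut-2-en-1-yl)-2H-chromen-6-yl]propane-1,3-diol, C1 epimers | COc1c(C(O)C[C@@H](O)c2c(OCOC)cccc2OCOC)c(F)c(CC=C(C)C)c2OC(C)(C)C=Cc12
F4 | step 12 | (2R)-2-[2,6-bis(methoxymethoxy)phenyl]-5-methoxy-8,8-dimethyl-10-(3-methylbut-2-en-1-yl)-3,4-dihydro-2H,8H-pyrano[3,2-g]chromen-4-ol, C4 epimers | COc1c2c(c(CC=C(C)C)c3c1C(O)C[C@@H](O3)c1c(OCOC)cccc1OCOC)OC(C)(C)C=C2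
F5 | step 13 | (2R)-2-[2,6-bis(trimethylsilyloxy)phenyl]-5-methoxy-8,8-dimethyl-10-(3-methylbut-2-en-1-yl)-2,3-dihydro-4H,8H-pyrano[3,2-g]chromen-4-one | COc1c2c(c(CC=C(C)C)c3c1C(=O)C[C@@H](O3)c1c(O[Si](C)(C)C)cccc1O[Si](C)(C)C)OC(C)(C)C=C2
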